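The seven-membered ring B is closed last, by ring-closing metathesis that creates the C8=C9 trisubstituted alkene (daucane numbering) from a C10 vinyl ketone and a C6-bound methallyl group held cis on a preformed cyclopentane. Ten of the fifteen skeletal carbons, including the C4 carbinol stereocentre with its isopropyl group, come from (S)-terpinen-4-ol (ozonolysis, aldol ring contraction). A silicon tether on O4 delivers C10 to C1 by radical cyclisation, and a cis-fused lactol, then a γ-lactone bridging C10 and O6, fix C5, differentiate the two secondary oxygens and release the dienone for the key step.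

Key step: step 9

Remark on numbering: daucane numbering is used for the target and late intermediates. C1 is the quaternary ring-fusion carbon bearing CH3-15, C2 and C3 are the ring A methylenes, C4 is the carbinol carbon bearing the isopropyl group, C5 is the ring-fusion CH, C6 is CH–O(aroyl), C7 is CH2, C8 is C(CH3)=, C9 is =CH and C10 is CH–O(tigloyl). Ring A is the cyclopentane and ring B the cycloheptene. The target is (1R,4R,5S,6R,10R) and cis-fused (H-5 and CH3-15 cis).

Assumption: (S)-(+)-terpinen-4-ol is used in enantiopure form; commercial lots differ in enantiomeric purity.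

Step 1
Reactants: 1 (S)-(+)-terpinen-4-ol
Product: 2 (bromomethyl)dimethylsilyl ether of 1
Conditions: BrCH2SiMe2Cl, Et3N, DMAP (cat.), CH2Cl2, 0 °C → rt
Reagents that add atoms: (bromomethyl)chlorodimethylsilane, C[Si](C)(Cl)CBr
Why: DMAP-catalysed silylation of the tertiary alcohol installs a group that protects O4 against β-elimination and retro-aldol cleavage in steps 2 and 3 and later serves as the radical tether.

Step 2
Reactants: 2 silyl ether
Product: 4 (3S)-3-{[(bromomethyl)dimethylsilyl]oxy}-6-oxo-3-(propan-2-yl)heptanal, via ozonide 3 (not isolated)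
Conditions: O3, CH2Cl2, −78 °C; then Me2S, −78 °C → rt
Reagents that add atoms: ozone, [O-][O+]=O
Why: Ozonolysis with reductive work-up cleaves the only C=C bond to the 1,6-keto aldehyde and leaves the stereocentre untouched.

Step 3
Reactants: 4 keto aldehyde
Product: 6 (5R)-5-{[(bromomethyl)dimethylsilyl]oxy}-2-methyl-5-(propan-2-yl)cyclopent-1-ene-1-carbaldehyde, via aldol adduct 5 (not isolated)
Conditions: Bn2NH·CF3CO2H (0.3 equiv), PhMe, 50 °C
Reagents that add atoms: none
Why: Amine-salt-catalysed intramolecular aldol condensation (enamine of the aldehyde attacks the methyl ketone, then dehydration) should give the 2-methylcyclopent-1-enecarbaldehyde, the usual outcome for 6-oxoheptanals under these conditions.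

Step 4
Reactants: 6 enal
Product: 9 cis-fused lactol 3a-methyl-6-(propan-2-yl)hexahydro-1H-cyclopenta[c]furan-1,6-diol, via siloxane aldehyde 7 (not isolated), via hydroxy aldehyde 8 (not isolated)
Conditions: Bu3SnH (syringe pump), AIBN (cat.), PhH, 80 °C; then KF, KHCO3, 30% H2O2, THF/MeOH, rt
Reagents that add atoms: hydrogen peroxide, OO
Why: In this silicon-tethered radical cyclisation the nucleophilic α-silyl radical should add 6-endo to the β-carbon of the enal (5-exo would attack the fully substituted α-carbon against polarity), so the new C1–C10 bond is necessarily cis to O4 and sets the quaternary C1; Tamao oxidation then frees the CH2OH group with cleavage of the Si–O bond, and the epimerisable aldehyde is funnelled under the bicarbonate conditions into the cis-fused lactol, which fixes C5.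

Step 5
Reactants: 9 lactol
Product: 11 3a-methyl-6-(propan-2-yl)-6-[(triethylsilyl)oxy]hexahydro-1H-cyclopenta[c]furan-1-ol, via bis(triethylsilyl) ether 10 (not isolated)
Conditions: Et3SiOTf (2.5 equiv), 2,6-lutidine, CH2Cl2, −78 → 0 °C; then AcOH/THF/H2O, rt
Reagents that add atoms: triethylsilyl trifluoromethanesulfonate, CC[Si](CC)(CC)OS(=O)(=O)C(F)(F)F
Why: Exhaustive silylation followed by selective hydrolysis of the labile anomeric silyl acetal leaves the robust tertiary TES ether, which removes O4 as a chelation site before the carbonyl additions.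

Step 6
Reactants: 11 lactol; 12 2-methylallylmagnesium chloride
Product: 13 diol (1R)-1-{2-(hydroxymethyl)-2-methyl-5-(propan-2-yl)-5-[(triethylsilyl)oxy]cyclopentyl}-3-methylbut-3-en-1-ol
Conditions: 12 (3.5 equiv), THF, −78 → 0 °C; aq. NH4Cl
Reagents that add atoms: none
Why: Grignard addition to the ring-opened magnesium lactolate: the aldehyde, held by the C10 alkoxide in a seven-membered chelate, should be attacked anti to the bulky C4(OSiEt3)(i-Pr) carbon (Felkin–Anh sense), favouring the 6R carbinol.

Step 7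
Reactants: 13 diol
Product: 15 γ-lactone 6a-methyl-3-(2-methylprop-2-en-1-yl)-4-(propan-2-yl)-4-[(triethylsilyl)oxy]hexahydro-1H-cyclopenta[c]furan-1-one, via lactol 14 (not isolated)
Conditions: TEMPO (0.2 equiv), PhI(OAc)2 (2.5 equiv), CH2Cl2, rt
Reagents that add atoms: none
Why: TEMPO/PhI(OAc)2 oxidises the primary alcohol chemoselectively; the aldehyde is captured by the C6 hydroxyl as a lactol and oxidised on to the lactone, which masks O6 and raises C10 to the acyl level.

Step 8
Reactants: 15 lactone; 16 vinylmagnesium bromide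
Product: 18 hydroxy dienone 1-{2-[(1R)-1-hydroxy-3-methylbut-3-en-1-yl]-1-methyl-3-(propan-2-yl)-3-[(triethylsilyl)oxy]cyclopentyl}prop-2-en-1-one, via hemiketal 17 (not isolated)
Conditions: 16 (1.3 equiv), THF, −78 → −40 °C; aq. NH4Cl
Reagents that add atoms: none
Why: Mono-addition to the hindered, non-enolisable lactone should stop at the magnesium hemiketal, which on work-up opens to the γ-hydroxy vinyl ketone (ring-chain tautomers), freeing O6 and placing the second alkene on C10.

Step 9
Reactants: 18 hydroxy dienone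
Product: 19 (1R,4R,5S,6R)-6-hydroxy-4-[(triethylsilyl)oxy]dauc-8-en-10-one
Conditions: second-generation Hoveyda–Grubbs catalyst RuCl2(=CH-C6H4-2-O-i-Pr)(H2IMes) (10 mol %), PhMe (2 mM), 80 °C, argon sparge
Reagents that add atoms: none
Why: Ruthenium-alkylidene-catalysed ring-closing olefin metathesis ([2+2] cycloaddition and cycloreversion): the catalyst loads onto one terminal alkene of 18 and intramolecular metathesis with the other joins C8 to C9 with loss of ethene. The closest known reaction type is ring-closing metathesis of vinyl ketones with 1,1-disubstituted alkenes to β-methylcycloalkenones. Ring B, the seven-membered carbocycle, is closed by C8=C9 bond formation between two chains on adjacent, cis-disposed ring A carbons, so the alkene is necessarily Z (endocyclic) and conjugated with the C10 ketone. No new stereocentre is formed, and C1, C4, C5 and C6 are carried through unchanged. The step needs ring closure to win over intermolecular cross-metathesis and alkene migration, which the cis relationship of the two arms (fixed in lactone 15), the low homodimerisation tendency of both alkenes, and high dilution with removal of ethene should secure. The hemiketal tautomer of 18 leads to the same product, since its ring closure gives the bridged hemiketal tautomer of 19.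

Step 10
Reactants: 19 hydroxy enone; 20 4-[(tert-butyldimethylsilyl)oxy]benzoic acid
Product: 21 (1R,4R,5S,6R)-10-oxo-4-[(triethylsilyl)oxy]dauc-8-en-6-yl 4-[(tert-butyldimethylsilyl)oxy]benzoate
Conditions: 20 (1.5 equiv), DCC, DMAP, CH2Cl2, 0 °C → rt
Reagents that add atoms: none
Why: Steglich esterification of the only free hydroxyl (O4 is silylated, C10 is a ketone).

Step 11
Reactants: 21 keto ester
Product: 22 (1R,4R,5S,6R,10R)-10-hydroxy-4-[(triethylsilyl)oxy]dauc-8-en-6-yl 4-[(tert-butyldimethylsilyl)oxy]benzoate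
Conditions: (S)-2-methyl-CBS-oxazaborolidine (1 equiv), catecholborane, PhMe/CH2Cl2, −78 → −40 °C
Reagents that add atoms: none
Why: In this Corey–Bakshi–Shibata 1,2-reduction the ketone should bind with the quaternary C1 side as the large group and the C9 alkenyl side as the small group, so the (S)-catalyst should give the 10R allylic alcohol (OH cis to CH3-15) under reagent control.

Step 12
Reactants: 22 allylic alcohol; 23 tigloyl chloride
Product: 24 (1R,4R,5S,6R,10R)-10-[(E)-2-methylbut-2-enoyloxy]-4-[(triethylsilyl)oxy]dauc-8-en-6-yl 4-[(tert-butyldimethylsilyl)oxy]benzoate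
Conditions: 23 (2 equiv), pyridine, DMAP (cat.), CH2Cl2, 0 °C → rt
Reagents that add atoms: none
Why: DMAP-catalysed acylation of the only free hydroxyl with the configurationally stable (E)-acid chloride; pyridine as base avoids ketene formation and deconjugation.

Step 13
Reactants: 24 bis-silyl diester
Product: 26 (1R,4R,5S,6R,10R)-4-hydroxy-6-(4-hydroxybenzoyloxy)-10-[(E)-2-methylbut-2-enoyloxy]dauc-8-ene, via phenol 25 (not isolated)
Conditions: HF·pyridine, pyridine/THF, 0 °C → rt
Reagents that add atoms: none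
Why: Fluoride cleavage of the aryl TBS and tertiary TES ethers under mildly acidic, non-nucleophilic conditions that should avoid acyl migration and ester cleavage.

Compound list
1 | (S)-(+)-terpinen-4-ol, (1S)-4-methyl-1-(propan-2-yl)cyclohex-3-en-1-ol | CC1=CC[C@@](O)(CC1)C(C)C | starting material
2 | (S)-(bromomethyl)dimethyl{[4-methyl-1-(propan-2-yl)cyclohex-3-en-1-yl]oxy}silane | CC1=CC[C@@](O[Si](C)(C)CBr)(CC1)C(C)C | intermediate
3 | ozonide of 2 (1,2,4-trioxolane across the former C=C) | CC12CC[C@@](O[Si](C)(C)CBr)(C(C)C)CC(OO1)O2 | intermediate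
4 | (3S)-3-{[(bromomethyl)dimethylsilyl]oxy}-6-oxo-3-(propan-2-yl)heptanal | CC(=O)CC[C@](O[Si](C)(C)CBr)(CC=O)C(C)C | intermediate
5 | aldol adduct, 5-{[(bromomethyl)dimethylsilyl]oxy}-2-hydroxy-2-methyl-5-(propan-2-yl)cyclopentane-1-carbaldehyde (C5 as in 6) | O=CC1C(C)(O)CC[C@@]1(O[Si](C)(C)CBr)C(C)C | intermediate
6 | (5R)-5-{[(bromomethyl)dimethylsilyl]oxy}-2-methyl-5-(propan-2-yl)cyclopent-1-ene-1-carbaldehyde | O=CC1=C(C)CC[C@@]1(O[Si](C)(C)CBr)C(C)C | intermediate
7 | 3,3,5-trimethyl-1-(propan-2-yl)-2-oxa-3-silabicyclo[3.2.1]octane-8-carbaldehyde (C8 epimers) | O=CC1[C@@]2(C)CC[C@@]1(O[Si](C)(C)C2)C(C)C | intermediate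
8 | 5-hydroxy-2-(hydroxymethyl)-2-methyl-5-(propan-2-yl)cyclopentane-1-carbaldehyde (CH2OH cis to OH; epimers at the CHO carbon) | O=CC1[C@](C)(CO)CC[C@@]1(O)C(C)C | intermediate
9 | cis-fused lactol 3a-methyl-6-(propan-2-yl)hexahydro-1H-cyclopenta[c]furan-1,6-diol (anomers; C1, C4, C5 of the target set) | OC1OC[C@]2(C)CC[C@@](O)(C(C)C)[C@H]12 | intermediate
10 | bis(triethylsilyl) ether of 9 | CC[Si](CC)(CC)OC1OC[C@]2(C)CC[C@@](O[Si](CC)(CC)CC)(C(C)C)[C@H]12 | intermediate
11 | 3a-methyl-6-(propan-2-yl)-6-[(triethylsilyl)oxy]hexahydro-1H-cyclopenta[c]furan-1-ol (anomers) | OC1OC[C@]2(C)CC[C@@](O[Si](CC)(CC)CC)(C(C)C)[C@H]12 | intermediate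
12 | 2-methylallylmagnesium chloride | CC(=C)C[Mg]Cl | starting material
13 | (1R)-1-{2-(hydroxymethyl)-2-methyl-5-(propan-2-yl)-5-[(triethylsilyl)oxy]cyclopentyl}-3-methylbut-3-en-1-ol (ring centres as in the target) | OC[C@]1(C)CC[C@@](O[Si](CC)(CC)CC)(C(C)C)[C@@H]1[C@H](O)CC(C)=C | intermediate
14 | lactol 6a-methyl-3-(2-methylprop-2-en-1-yl)-4-(propan-2-yl)-4-[(triethylsilyl)oxy]hexahydro-1H-cyclopenta[c]furan-1-ol | OC1O[C@H](CC(C)=C)[C@@H]2[C@@]1(C)CC[C@@]2(O[Si](CC)(CC)CC)C(C)C | intermediate
15 | cis-fused γ-lactone 6a-methyl-3-(2-methylprop-2-en-1-yl)-4-(propan-2-yl)-4-[(triethylsilyl)oxy]hexahydro-1H-cyclopenta[c]furan-1-one (methallyl on the convex face) | O=C1O[C@H](CC(C)=C)[C@@H]2[C@@]1(C)CC[C@@]2(O[Si](CC)(CC)CC)C(C)C | intermediate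
16 | vinylmagnesium bromide | C=C[Mg]Br | starting material
17 | hemiketal 1-ethenyl-6a-methyl-3-(2-methylprop-2-en-1-yl)-4-(propan-2-yl)-4-[(triethylsilyl)oxy]hexahydro-1H-cyclopenta[c]furan-1-ol | OC1(C=C)O[C@H](CC(C)=C)[C@@H]2[C@@]1(C)CC[C@@]2(O[Si](CC)(CC)CC)C(C)C | intermediate
18 | 1-{2-[(1R)-1-hydroxy-3-methylbut-3-en-1-yl]-1-methyl-3-(propan-2-yl)-3-[(triethylsilyl)oxy]cyclopentyl}prop-2-en-1-one (ring centres as in the target) | C=CC(=O)[C@]1(C)CC[C@@](O[Si](CC)(CC)CC)(C(C)C)[C@@H]1[C@H](O)CC(C)=C | intermediate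
19 | (1R,4R,5S,6R)-6-hydroxy-4-[(triethylsilyl)oxy]dauc-8-en-10-one (cis-fused) | O=C1C=C(C)C[C@@H](O)[C@@H]2[C@@]1(C)CC[C@@]2(O[Si](CC)(CC)CC)C(C)C | intermediate
20 | 4-[(tert-butyldimethylsilyl)oxy]benzoic acid | CC(C)(C)[Si](C)(C)Oc1ccc(cc1)C(O)=O | starting material
21 | (1R,4R,5S,6R)-10-oxo-4-[(triethylsilyl)oxy]dauc-8-en-6-yl 4-[(tert-butyldimethylsilyl)oxy]benzoate | O=C1C=C(C)C[C@@H](OC(=O)c3ccc(O[Si](C)(C)C(C)(C)C)cc3)[C@@H]2[C@@]1(C)CC[C@@]2(O[Si](CC)(CC)CC)C(C)C | intermediate
22 | (1R,4R,5S,6R,10R)-10-hydroxy-4-[(triethylsilyl)oxy]dauc-8-en-6-yl 4-[(tert-butyldimethylsilyl)oxy]benzoate | O[C@@H]1C=C(C)C[C@@H](OC(=O)c3ccc(O[Si](C)(C)C(C)(C)C)cc3)[C@@H]2[C@@]1(C)CC[C@@]2(O[Si](CC)(CC)CC)C(C)C | intermediate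
23 | tigloyl chloride, (E)-2-methylbut-2-enoyl chloride | C/C=C(\C)C(Cl)=O | starting material
24 | (1R,4R,5S,6R,10R)-10-[(E)-2-methylbut-2-enoyloxy]-4-[(triethylsilyl)oxy]dauc-8-en-6-yl 4-[(tert-butyldimethylsilyl)oxy]benzoate | C/C=C(\C)C(=O)O[C@@H]1C=C(C)C[C@@H](OC(=O)c3ccc(O[Si](C)(C)C(C)(C)C)cc3)[C@@H]2[C@@]1(C)CC[C@@]2(O[Si](CC)(CC)CC)C(C)C | intermediate
25 | (1R,4R,5S,6R,10R)-10-[(E)-2-methylbut-2-enoyloxy]-4-[(triethylsilyl)oxy]dauc-8-en-6-yl 4-hydroxybenzoate | C/C=C(\C)C(=O)O[C@@H]1C=C(C)C[C@@H](OC(=O)c3ccc(O)cc3)[C@@H]2[C@@]1(C)CC[C@@]2(O[Si](CC)(CC)CC)C(C)C | intermediate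
26 | (1R,4R,5S,6R,10R)-4-hydroxy-6-(4-hydroxybenzoyloxy)-10-[(E)-2-methylbut-2-enoyloxy]dauc-8-ene (cis-fused) | C/C=C(\C)C(=O)O[C@@H]1C=C(C)C[C@@H](OC(=O)c2ccc(O)cc2)[C@@H]2[C@@]1(C)CC[C@@]2(O)C(C)C | target

Total step count: 13. Longest linear sequence: 13 steps (1 → 26).

Steps most likely to fail

Step 4. The α-silyl radical may close 5-exo onto the α-carbon or be reduced before it cyclises, and the aldehyde may be degraded by peroxide before the lactol forms. The fallback is an intermolecular organocopper route that sets out from 1 and returns at 11. Compound 1 is converted with Et3SiOTf and 2,6-lutidine into the triethylsilyl ether of terpinen-4-ol F1. Ozonolysis with Me2S work-up gives the TES-protected keto aldehyde F2, and Bn2NH·CF3CO2H cyclises it to the TES-protected enal F3. Conjugate addition of (isopropoxydimethylsilyl)methylmagnesium chloride, catalysed by CuBr·SMe2 with Me3SiCl in THF at −78 °C, gives the trimethylsilyl enol ether F4, which is hydrolysed on work-up to the β-(silylmethyl) aldehyde F5. Tamao oxidation (KF, KHCO3, H2O2) unveils the hydroxymethyl group and the product closes to lactol 11. In this variant the C1 configuration rests on attack of the organocopper reagent anti to the isopropyl group and is less secure than with the tether.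

Step 6. Facial selectivity of the addition to the aldehyde may be poor, because both neighbours of C5 are fully substituted carbons. The fallback corrects C6 by oxidation and reduction in the bicycle; it sets out from 19 when this is accompanied or replaced by its C6 epimer F6, and returns at 19. Dess–Martin oxidation of the material converges on the ene-dione F7. NaBH4 in CH2Cl2/MeOH at −78 °C should then reduce the saturated C6 ketone in preference to the conjugated C10 ketone. Hydride should arrive on the convex face of the cis-fused bicycle (the face of H-5 and CH3-15), which places the hydroxyl on the ring A side as in 19.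

Step 11. Reagent control may be overridden by the substrate, or the hindered enone may react sluggishly, so that the C10 carbinol forms with poor facial selectivity. The fallback creates the C10 carbinol before ring closure; it sets out from 13 and returns at 22. Selective silylation of the primary hydroxyl (Et3SiCl, imidazole) gives the bis(triethylsilyl) ether F8. Steglich esterification with 20 gives the C6 benzoate F9. Swern oxidation, which cleaves and oxidises a primary triethylsilyl ether directly, gives the neopentyl aldehyde F10. Vinylmagnesium bromide 16 at −78 °C should add under Felkin–Anh control (C5 as the large group, approach past CH3-15) to give the (10R)-allylic alcohol F11. Ring-closing metathesis of F11 with the same ruthenium catalyst closes ring B and gives 22.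

Further compounds
F1 | step 4 | triethylsilyl ether of terpinen-4-ol | CC1=CC[C@@](O[Si](CC)(CC)CC)(CC1)C(C)C
F2 | step 4 | (3S)-6-oxo-3-(propan-2-yl)-3-[(triethylsilyl)oxy]heptanal | CC(=O)CC[C@](O[Si](CC)(CC)CC)(CC=O)C(C)C
F3 | step 4 | (5R)-2-methyl-5-(propan-2-yl)-5-[(triethylsilyl)oxy]cyclopent-1-ene-1-carbaldehyde | O=CC1=C(C)CC[C@@]1(O[Si](CC)(CC)CC)C(C)C
F4 | step 4 | trimethylsilyl enol ether of the conjugate adduct | C[Si](C)(C)OC=C1[C@](C)(C[Si](C)(C)OC(C)C)CC[C@@]1(O[Si](CC)(CC)CC)C(C)C
F5 | step 4 | 2-{[isopropoxy(dimethyl)silyl]methyl}-2-methyl-5-(propan-2-yl)-5-[(triethylsilyl)oxy]cyclopentane-1-carbaldehyde | O=CC1[C@](C)(C[Si](C)(C)OC(C)C)CC[C@@]1(O[Si](CC)(CC)CC)C(C)C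
F6 | step 6 | (1R,4R,5S,6S)-6-hydroxy-4-[(triethylsilyl)oxy]dauc-8-en-10-one (C6 epimer of 19) | O=C1C=C(C)C[C@H](O)[C@@H]2[C@@]1(C)CC[C@@]2(O[Si](CC)(CC)CC)C(C)C
F7 | step 6 | (1R,4R,5R)-4-[(triethylsilyl)oxy]dauc-8-ene-6,10-dione | O=C1C=C(C)CC(=O)[C@@H]2[C@@]1(C)CC[C@@]2(O[Si](CC)(CC)CC)C(C)C
F8 | step 11 | primary triethylsilyl ether of 13 | CC[Si](CC)(CC)OC[C@]1(C)CC[C@@](O[Si](CC)(CC)CC)(C(C)C)[C@@H]1[C@H](O)CC(C)=C
F9 | step 11 | 4-[(tert-butyldimethylsilyl)oxy]benzoate of F8 | CC[Si](CC)(CC)OC[C@]1(C)CC[C@@](O[Si](CC)(CC)CC)(C(C)C)[C@@H]1[C@H](OC(=O)c2ccc(O[Si](C)(C)C(C)(C)C)cc2)CC(C)=C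
F10 | step 11 | C10 aldehyde | O=C[C@]1(C)CC[C@@](O[Si](CC)(CC)CC)(C(C)C)[C@@H]1[C@H](OC(=O)c2ccc(O[Si](C)(C)C(C)(C)C)cc2)CC(C)=C
F11 | step 11 | (10R)-allylic alcohol diene | C=C[C@@H](O)[C@]1(C)CC[C@@](O[Si](CC)(CC)CC)(C(C)C)[C@@H]1[C@H](OC(=O)c2ccc(O[Si](C)(C)C(C)(C)C)cc2)CC(C)=C
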